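**Strategy.** The route rests on cutting the O1–C3 bond of the 1,2-dioxane together with the Cα–C(=O) and C–OMe bonds of the acetate arm. C3 carries both the ring oxygen O1 and the CH2CO2Me group. This is the pattern left when a peroxide oxygen adds to the inner carbon of a terminal alkene and the outer carbon then takes up CO and methanol. One palladium-mediated operation should therefore close the dioxane ring 6-exo, set C3 trans to the C4 methyl and install the ester. Its precursor is the open-chain tertiary hydroperoxide (2S,4R,6R)-4-hydroperoxy-4,6-dimethyloct-7-en-2-ol, with ring carbons C4 and C6 already set and a spectator carbinol.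

Key step: step 12

Remark (locants): acyclic intermediates use the oct-7-ene numbering of the hydroperoxide (C1–C8); after ring closure the ring is O1, O2, C3–C6, the acetate CH2 is Cα and the side chain is C1'–C6'.

Remark (chemistry): the carbinol carbon C2 of the hydroperoxide is a spectator whose configuration is erased by the later oxidation; its hydroxyl stays free because it is released in the step that installs the hydroperoxide and can reach the alkene only through a seven-membered ring. (R)-But-3-yn-2-ol and diethyl allylphosphonate are taken as commercial.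

## Route

Step 1
Reactants: 1 (R)-but-3-yn-2-ol
Product: 2 (R)-tert-butyl(but-3-yn-2-yloxy)dimethylsilane
Conditions: TBSCl, imidazole, CH2Cl2, 0 °C → rt
Reagents that add atoms: tert-butyldimethylsilyl chloride, CC(C)(C)[Si](C)(C)Cl
Why: Routine silyl ether formation at a secondary alcohol that leaves the carbinol centre untouched, and the bulky ether later steers zirconium to the distal alkyne carbon.

Step 2
Reactants: 2 (R)-tert-butyl(but-3-yn-2-yloxy)dimethylsilane
Product: 4 (R)-tert-butyldimethyl(pent-3-yn-2-yloxy)silane, via lithium acetylide 3 (not isolated)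
Conditions: n-BuLi, THF, −78 °C; MeI, −78 °C → rt
Reagents that add atoms: iodomethane, CI; n-butyllithium, [Li]CCCC (its lithium stays only in intermediate 3)
Why: Deprotonation of the terminal alkyne and SN2 methylation of the acetylide (alkyne alkylation), with no stereocentre involved.

Step 3
Reactants: 4 (R)-tert-butyldimethyl(pent-3-yn-2-yloxy)silane
Product: 6 tert-butyl{[(2R,3E)-4-iodopent-3-en-2-yl]oxy}dimethylsilane, via alkenylzirconocene chloride 5 (not isolated)
Conditions: Cp2Zr(H)Cl (2 equiv), THF, rt → 45 °C; then I2, THF, 0 °C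
Reagents that add atoms: iodine, II; Cp2Zr(H)Cl, [H][Zr](Cl)(C1C=CC=C1)C1C=CC=C1 (its zirconium stays only in intermediate 5)
Why: Hydrozirconation is a syn addition that should place zirconium on the methyl-bearing alkyne carbon, away from the branched silyloxy centre, and iodinolysis of the C–Zr bond goes with retention, so the (E)-iodide with methyl cis to the carbinol carbon should result.

Step 4
Reactants: 7 methyl (R)-3-hydroxy-2-methylpropanoate
Product: 8 methyl (S)-3-iodo-2-methylpropanoate
Conditions: I2, PPh3, imidazole, CH2Cl2, 0 °C → rt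
Reagents that add atoms: iodine, II
Why: Appel-type iodination of the primary alcohol that does not touch the α-stereocentre (the descriptor changes only because CH2I outranks the ester).

Step 5
Reactants: 8 methyl (S)-3-iodo-2-methylpropanoate; 6 tert-butyl{[(2R,3E)-4-iodopent-3-en-2-yl]oxy}dimethylsilane
Product: 10 methyl (2R,4E,6R)-6-[(tert-butyldimethylsilyl)oxy]-2,4-dimethylhept-4-enoate, via alkylzinc iodide 9 (not isolated)
Conditions: Zn dust (activated with BrCH2CH2Br and Me3SiCl), DMF, rt; then 6, PdCl2(dppf) (5 mol %), DMF/THF, rt → 40 °C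
Reagents that add atoms: zinc, [Zn] (stays only in intermediate 9)
Why: Zinc insertion should give a configurationally stable β-zincio ester that undergoes Negishi sp3–sp2 coupling with retention of alkene geometry, both stereocentres being spectators.

Step 6
Reactants: 10 methyl (2R,4E,6R)-6-[(tert-butyldimethylsilyl)oxy]-2,4-dimethylhept-4-enoate
Product: 12 tert-butyl{[(2R,3E,6R)-4,6-dimethylocta-3,7-dien-2-yl]oxy}dimethylsilane, via aldehyde 11 (not isolated)
Conditions: iBu2AlH (1.1 equiv), CH2Cl2, −78 °C; then Ph3P=CH2 (from Ph3PCH3Br and KN(SiMe3)2, THF), −78 °C → rt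
Reagents that add atoms: methyltriphenylphosphonium bromide, C[P+](c1ccccc1)(c1ccccc1)c1ccccc1.[Br-] (delivers CH2 as methylenetriphenylphosphorane, C=P(c1ccccc1)(c1ccccc1)c1ccccc1)
Why: Partial ester reduction to the aluminium hemiacetal followed by in situ Wittig methylenation of the released aldehyde avoids isolating the epimerisable α-methyl aldehyde, so C6 should be carried through unchanged.

Step 7
Reactants: 12 tert-butyl{[(2R,3E,6R)-4,6-dimethylocta-3,7-dien-2-yl]oxy}dimethylsilane
Product: 13 (2R,3E,6R)-4,6-dimethylocta-3,7-dien-2-ol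
Conditions: Bu4NF, THF, 0 °C → rt
Reagents that add atoms: none
Why: Fluoride cleavage of the silyl ether (desilylation) frees the allylic hydroxyl needed to direct the epoxidation.

Step 8
Reactants: 13 (2R,3E,6R)-4,6-dimethylocta-3,7-dien-2-ol
Product: 14 (2R,3S,4S,6R)-3,4-epoxy-4,6-dimethyloct-7-en-2-ol
Conditions: mCPBA (1.05 equiv), CH2Cl2, −20 → 0 °C
Reagents that add atoms: 3-chloroperoxybenzoic acid, OOC(=O)c1cccc(Cl)c1
Why: Hydroxyl-directed peracid epoxidation in which allylic 1,3-strain from the C4 methyl cis to the carbinol holds the C2–H in the alkene plane, so the hydrogen-bonded peracid should attack the face that gives the threo epoxy alcohol and set C3 and C4 from C2, while the electron-rich trisubstituted alkene reacts far faster than the vinyl group.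

Step 9
Reactants: 14 (2R,3S,4S,6R)-3,4-epoxy-4,6-dimethyloct-7-en-2-ol
Product: 15 (2R,4S,6R)-4,6-dimethyloct-7-ene-2,4-diol
Conditions: NaAlH2(OCH2CH2OMe)2, THF, 0 °C → rt
Reagents that add atoms: none
Why: Regioselective hydride opening of a 2,3-epoxy alcohol, in which delivery from the aluminium alkoxide and the lower substitution both send hydride to C3, so the C4–O bond and its configuration should stay intact.

Step 10
Reactants: 15 (2R,4S,6R)-4,6-dimethyloct-7-ene-2,4-diol
Product: 17 (2S,4S)-2,4-dimethyl-2-[(2R)-2-methylbut-3-en-1-yl]oxetane, via monotosylate 16 (not isolated)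
Conditions: n-BuLi (1.0 equiv), THF, 0 °C; TsCl (1.0 equiv), 0 °C → rt; n-BuLi (1.05 equiv), 0 → 50 °C
Reagents that add atoms: 4-methylbenzenesulfonyl chloride, Cc1ccc(cc1)S(Cl)(=O)=O (its tosyl group stays only in intermediate 16)
Why: Selective sulfonylation of the secondary hydroxyl followed by intramolecular Williamson etherification (4-exo-tet) by the tertiary alkoxide, with inversion at C2 and retention at C4, should give the oxetane with its two ring methyls cis.

Step 11
Reactants: 17 (2S,4S)-2,4-dimethyl-2-[(2R)-2-methylbut-3-en-1-yl]oxetane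
Product: 18 (2S,4R,6R)-4-hydroperoxy-4,6-dimethyloct-7-en-2-ol
Conditions: anhydrous H2O2 in Et2O (excess), Me3SiOTf (0.5 equiv), −78 → −20 °C
Reagents that add atoms: hydrogen peroxide, OO
Why: Lewis-acid-promoted perhydrolysis of an oxetane, in which H2O2 should attack the activated tertiary ring carbon in an SN2-like opening with inversion, setting the (4R) tertiary hydroperoxide and releasing the C2 hydroxyl.

Step 12
Reactants: 18 (2S,4R,6R)-4-hydroperoxy-4,6-dimethyloct-7-en-2-ol; 19 carbon monoxide; 20 methanol
Product: 21 methyl 2-[(3S,4R,6R)-6-[(2S)-2-hydroxypropyl]-4,6-dimethyl-1,2-dioxan-3-yl]acetate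
Conditions: PdCl2(MeCN)2 (10 mol %), 1,4-benzoquinone (1.5 equiv), CO (1 atm), MeOH/CH2Cl2 1:1, 0 °C → rt, dark
Reagents that add atoms: carbon monoxide, [C-]#[O+]; methanol, CO
Why: Proposed new method: divalent palladium should bind the monosubstituted C7=C8 alkene of 18, the tertiary hydroperoxide oxygen should add to the inner carbon (the future C3), and the primary Cα–palladium bond should then insert CO and be cleaved by methanol, after which benzoquinone returns zerovalent palladium to the divalent state. The closest known reaction types, merged here, are the palladium-catalysed intramolecular alkoxycarbonylation of hydroxy alkenes to tetrahydropyran-2-ylacetates and the Pd(OAc)2/benzoquinone cyclisation of unsaturated hydroperoxides to 1,2-dioxanes. The 1,2-dioxane ring is closed 6-exo-trig through the O1–C3 bond. C3 is the only new stereocentre and is set by substrate control in a chair-like transition state with the C4 methyl, the C6 hydroxypropyl arm and the palladium-bound CH2 equatorial and the C6 methyl axial, which should give the 3,4-trans (3S) product. The step needs this trans closure and needs carbonylation to outrun β-hydride loss and peroxide-cleaving ketonisation; the cis relation of the C4 methyl and the C6 arm locks the chair, a CO atmosphere with a phosphine-free chloride catalyst favours insertion, the free C2' hydroxyl could only close a seven-membered ring, and a copper-free oxidant spares the O–O bond.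

Step 13
Reactants: 21 methyl 2-[(3S,4R,6R)-6-[(2S)-2-hydroxypropyl]-4,6-dimethyl-1,2-dioxan-3-yl]acetate
Product: 22 methyl 2-[(3S,4R,6R)-4,6-dimethyl-6-(2-oxopropyl)-1,2-dioxan-3-yl]acetate
Conditions: Dess–Martin periodinane, CH2Cl2, 0 °C → rt
Reagents that add atoms: none
Why: Dess–Martin oxidation of the secondary alcohol under near-neutral conditions should spare the dialkyl peroxide and the ester and removes the spectator stereocentre.

Step 14
Reactants: 23 allylbenzene; 24 diethyl allylphosphonate
Product: 25 diethyl [(2E)-4-phenylbut-2-en-1-yl]phosphonate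
Conditions: second-generation Grubbs catalyst RuCl2(=CHPh)(PCy3)(H2IMes) (3 mol %), 23 in excess, CH2Cl2, 40 °C
Reagents that add atoms: none
Why: Olefin cross-metathesis of two terminal alkenes with loss of ethylene, in which excess allylbenzene drives the cross product and the (E)-isomer is favoured thermodynamically.

Step 15
Reactants: 22 methyl 2-[(3S,4R,6R)-4,6-dimethyl-6-(2-oxopropyl)-1,2-dioxan-3-yl]acetate; 25 diethyl [(2E)-4-phenylbut-2-en-1-yl]phosphonate
Product: 27 methyl 2-[(3S,4R,6R)-4,6-dimethyl-6-[(2E,4E)-2-methyl-6-phenylhexa-2,4-dien-1-yl]-1,2-dioxan-3-yl]acetate, via lithiated phosphonate 26 (not isolated)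
Conditions: 25 (1.5 equiv), LiN(SiMe3)2 (1.4 equiv), THF, −78 °C; then 22, −78 °C → rt
Reagents that add atoms: lithium bis(trimethylsilyl)amide, [Li]N([Si](C)(C)C)[Si](C)(C)C (its lithium stays only in intermediate 26)
Why: Horner–Wadsworth–Emmons olefination of the methyl ketone by the α-carbon of the allylic phosphonate anion, in which the new C2'=C3' bond should form E because the dienyl chain avoids the neopentyl-like C1' substituent, the C4'=C5' geometry comes from the reagent, and a pre-formed, sub-stoichiometric amide base keeps enolisation of the β-peroxy ketone low.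

## Compound list

1 | (R)-but-3-yn-2-ol | C[C@@H](O)C#C | starting material
2 | (R)-tert-butyl(but-3-yn-2-yloxy)dimethylsilane | C[C@@H](O[Si](C)(C)C(C)(C)C)C#C | intermediate
3 | lithium (3R)-3-[(tert-butyldimethylsilyl)oxy]but-1-yn-1-ide | C[C@@H](O[Si](C)(C)C(C)(C)C)C#C[Li] | intermediate
4 | (R)-tert-butyldimethyl(pent-3-yn-2-yloxy)silane | C[C@@H](O[Si](C)(C)C(C)(C)C)C#CC | intermediate
5 | chloro{(2E,4R)-4-[(tert-butyldimethylsilyl)oxy]pent-2-en-2-yl}bis(cyclopentadienyl)zirconium | C[C@@H](O[Si](C)(C)C(C)(C)C)/C=C(\C)[Zr](Cl)(C1C=CC=C1)C1C=CC=C1 | intermediate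
6 | tert-butyl{[(2R,3E)-4-iodopent-3-en-2-yl]oxy}dimethylsilane | C[C@@H](O[Si](C)(C)C(C)(C)C)/C=C(\C)I | intermediate
7 | methyl (R)-3-hydroxy-2-methylpropanoate | COC(=O)[C@H](C)CO | starting material
8 | methyl (S)-3-iodo-2-methylpropanoate | COC(=O)[C@H](C)CI | intermediate
9 | iodo[(2S)-3-methoxy-2-methyl-3-oxopropyl]zinc | COC(=O)[C@H](C)C[Zn]I | intermediate
10 | methyl (2R,4E,6R)-6-[(tert-butyldimethylsilyl)oxy]-2,4-dimethylhept-4-enoate | COC(=O)[C@H](C)C/C(C)=C/[C@@H](C)O[Si](C)(C)C(C)(C)C | intermediate
11 | (2R,4E,6R)-6-[(tert-butyldimethylsilyl)oxy]-2,4-dimethylhept-4-enal | O=C[C@H](C)C/C(C)=C/[C@@H](C)O[Si](C)(C)C(C)(C)C | intermediate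
12 | tert-butyl{[(2R,3E,6R)-4,6-dimethylocta-3,7-dien-2-yl]oxy}dimethylsilane | C=C[C@H](C)C/C(C)=C/[C@@H](C)O[Si](C)(C)C(C)(C)C | intermediate
13 | (2R,3E,6R)-4,6-dimethylocta-3,7-dien-2-ol | C=C[C@H](C)C/C(C)=C/[C@@H](C)O | intermediate
14 | (2R,3S,4S,6R)-3,4-epoxy-4,6-dimethyloct-7-en-2-ol, i.e. (1R)-1-{(2S,3S)-3-methyl-3-[(2R)-2-methylbut-3-en-1-yl]oxiran-2-yl}ethan-1-ol | C=C[C@H](C)C[C@]1(C)O[C@H]1[C@@H](C)O | intermediate
15 | (2R,4S,6R)-4,6-dimethyloct-7-ene-2,4-diol | C=C[C@H](C)C[C@](C)(O)C[C@@H](C)O | intermediate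
16 | (2R,4S,6R)-4-hydroxy-4,6-dimethyloct-7-en-2-yl 4-methylbenzenesulfonate | C=C[C@H](C)C[C@](C)(O)C[C@@H](C)OS(=O)(=O)c1ccc(C)cc1 | intermediate
17 | (2S,4S)-2,4-dimethyl-2-[(2R)-2-methylbut-3-en-1-yl]oxetane | C=C[C@H](C)C[C@@]1(C)C[C@H](C)O1 | intermediate
18 | (2S,4R,6R)-4-hydroperoxy-4,6-dimethyloct-7-en-2-ol | OO[C@@](C)(C[C@H](C)O)C[C@@H](C)C=C | intermediate
19 | carbon monoxide | [C-]#[O+] | starting material
20 | methanol | CO | starting material
21 | methyl 2-[(3S,4R,6R)-6-[(2S)-2-hydroxypropyl]-4,6-dimethyl-1,2-dioxan-3-yl]acetate | COC(=O)C[C@@H]1OO[C@@](C)(C[C@H](C)O)C[C@H]1C | intermediate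
22 | methyl 2-[(3S,4R,6R)-4,6-dimethyl-6-(2-oxopropyl)-1,2-dioxan-3-yl]acetate | COC(=O)C[C@@H]1OO[C@@](C)(CC(C)=O)C[C@H]1C | intermediate
23 | allylbenzene | C=CCc1ccccc1 | starting material
24 | diethyl allylphosphonate | C=CCP(=O)(OCC)OCC | starting material
25 | diethyl [(2E)-4-phenylbut-2-en-1-yl]phosphonate | CCOP(=O)(OCC)C/C=C/Cc1ccccc1 | intermediate
26 | diethyl [(2E)-1-lithio-4-phenylbut-2-en-1-yl]phosphonate | CCOP(=O)(OCC)C([Li])/C=C/Cc1ccccc1 | intermediate
27 | methyl 2-[(3S,4R,6R)-4,6-dimethyl-6-[(2E,4E)-2-methyl-6-phenylhexa-2,4-dien-1-yl]-1,2-dioxan-3-yl]acetate | COC(=O)C[C@@H]1OO[C@@](C)(C/C(C)=C/C=C/Cc2ccccc2)C[C@H]1C | target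

## Step count and risks

Total step count: 15. Longest linear sequence: 13 steps (steps 1–3, 5–13 and 15, from 1 to 27).

**Step 12 (key step).** The alkylpalladium intermediate may collapse by hydride shift with O–O cleavage to a methyl ketone, or zerovalent palladium formed under CO may reduce the hydroperoxide before carbonylation occurs; facial selectivity at C3 may also leak.

Fallback, from 17 back to 21. Cross-metathesis of 17 with methyl acrylate (second-generation Hoveyda–Grubbs catalyst RuCl2(=CH-2-iPrOC6H4)(H2IMes), CH2Cl2, 40 °C) should give methyl (2E,4R)-5-[(2S,4S)-2,4-dimethyloxetan-2-yl]-4-methylpent-2-enoate F1. Perhydrolysis under the conditions of step 11 should give methyl (2E,4R,6R,8S)-6-hydroperoxy-8-hydroxy-4,6-dimethylnon-2-enoate F2. Et2NH in CF3CH2OH should then close the ring by reversible intramolecular peroxy-Michael addition (6-exo-trig), which settles on the 3,4-trans ester 21.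

**Step 15.** The basic phosphonate anion may enolise the β-peroxy ketone and open the ring by retro-Michael loss of the peroxide, addition to the hindered methyl ketone may be slow, and E/Z control at C2'=C3' may be incomplete.

Fallback, from 22 back to 27. Boron-Wittig olefination of 22 with LiCH(Bpin)2 (from CH2(Bpin)2 and lithium 2,2,6,6-tetramethylpiperidide, THF, −78 °C) should give methyl 2-[(3S,4R,6R)-4,6-dimethyl-6-[(2E)-2-methyl-3-(4,4,5,5-tetramethyl-1,3,2-dioxaborolan-2-yl)prop-2-en-1-yl]-1,2-dioxan-3-yl]acetate F3, whose minor Z isomer is removed by chromatography. Separately, commercial prop-2-yn-1-ylbenzene is converted with Cp2Zr(H)Cl and then I2 into (E)-(3-iodoprop-2-en-1-yl)benzene F4. Suzuki–Miyaura coupling of F3 with F4 (PdCl2(dppf), K3PO4, THF/H2O, rt) joins C3' to C4' with both geometries already fixed and gives 27.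

**Step 11.** Ionisation at the tertiary oxetane carbon may erode the C4 configuration or lead to elimination, and some attack may occur at the secondary ring carbon.

Fallback, from 10 back to 22. Mukaiyama–Isayama peroxidation of 10 (Co(thd)2 with thd = 2,2,6,6-tetramethylheptane-3,5-dionate, O2, Et3SiH, ClCH2CH2Cl, rt) installs the tertiary peroxide by a radical path without stereocontrol and should give methyl (2R,6R)-6-[(tert-butyldimethylsilyl)oxy]-2,4-dimethyl-4-[(triethylsilyl)peroxy]heptanoate F5 as both C4 epimers. The one-pot reduction and methylenation of step 6 should give tert-butyl{[(2R,6R)-4,6-dimethyl-4-[(triethylsilyl)peroxy]oct-7-en-2-yl]oxy}dimethylsilane F6. Bu4NF removes both silyl groups, and chromatography separates (2R,4R,6R)-4-hydroperoxy-4,6-dimethyloct-7-en-2-ol F7 from its C4 epimer. F7 differs from 18 only at the spectator carbinol, so the conditions of step 12 should give methyl 2-[(3S,4R,6R)-6-[(2R)-2-hydroxypropyl]-4,6-dimethyl-1,2-dioxan-3-yl]acetate F8, and Dess–Martin oxidation as in step 13 returns to 22.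

## Further compounds

F1 | step 12 | methyl (2E,4R)-5-[(2S,4S)-2,4-dimethyloxetan-2-yl]-4-methylpent-2-enoate | COC(=O)/C=C/[C@H](C)C[C@@]1(C)C[C@H](C)O1
F2 | step 12 | methyl (2E,4R,6R,8S)-6-hydroperoxy-8-hydroxy-4,6-dimethylnon-2-enoate | COC(=O)/C=C/[C@H](C)C[C@@](C)(OO)C[C@H](C)O
F3 | step 15 | methyl 2-[(3S,4R,6R)-4,6-dimethyl-6-[(2E)-2-methyl-3-(4,4,5,5-tetramethyl-1,3,2-dioxaborolan-2-yl)prop-2-en-1-yl]-1,2-dioxan-3-yl]acetate | COC(=O)C[C@@H]1OO[C@@](C)(C/C(C)=C/B2OC(C)(C)C(C)(C)O2)C[C@H]1C
F4 | step 15 | (E)-(3-iodoprop-2-en-1-yl)benzene | I/C=C/Cc1ccccc1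
F5 | step 11 | methyl (2R,6R)-6-[(tert-butyldimethylsilyl)oxy]-2,4-dimethyl-4-[(triethylsilyl)peroxy]heptanoate (both C4 epimers) | COC(=O)[C@H](C)CC(C)(OO[Si](CC)(CC)CC)C[C@@H](C)O[Si](C)(C)C(C)(C)C
F6 | step 11 | tert-butyl{[(2R,6R)-4,6-dimethyl-4-[(triethylsilyl)peroxy]oct-7-en-2-yl]oxy}dimethylsilane (both C4 epimers) | C=C[C@H](C)CC(C)(OO[Si](CC)(CC)CC)C[C@@H](C)O[Si](C)(C)C(C)(C)C
F7 | step 11 | (2R,4R,6R)-4-hydroperoxy-4,6-dimethyloct-7-en-2-ol | C=C[C@H](C)C[C@@](C)(OO)C[C@@H](C)O
F8 | step 11 | methyl 2-[(3S,4R,6R)-6-[(2R)-2-hydroxypropyl]-4,6-dimethyl-1,2-dioxan-3-yl]acetate | COC(=O)C[C@@H]1OO[C@@](C)(C[C@@H](C)O)C[C@H]1C
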